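**Plan**

- Ring A carries the ring oxygen O1 (on C8a) and the C4 carbonyl (on C4a) on neighbouring carbons. After removal of the three MOM groups and of a temporary C5 chlorine, the retrosynthesis therefore cuts O1–C8a and C4–C4a together, leaving a C4a≡C8a aryne and an acyclic C2–C3–C4 hydroxy ester.
- The hydroxy ester is cut at C2–C3 (aldol) into a diprenylated ring B aldehyde and a MOM-glycolyl imide. The aryne precursor comes from 5-chlororesorcinol by two directed lithiations and an O→C silyl shift.
- Forward: ring A precursor (steps 1–6), ring B aldehyde (7–8), glycolyl imide (9–10), aldol and ester (11–12). Ring C is then closed between rings A and B in step 13; dechlorination and deprotection finish the synthesis (14–15).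
- Stereochemistry: C2 (R) and C3 (R) are both set in the auxiliary-controlled anti aldol of step 11 (anti in the chain corresponds to trans in the ring). No bond at C2 or C3 is broken afterwards.

Key step: step 13

Remark: atom labels (O1, C2, C3, C4, C4a, C5 to C8, C8a) follow flavanone numbering, MOM stands for methoxymethyl, and 3, 16 and 21 are taken as purchased.

**Route**

Step 1
Reactants: 1 5-chlororesorcinol (5-chlorobenzene-1,3-diol)
Product: 2 1-chloro-3,5-bis(methoxymethoxy)benzene
Conditions: MOMCl (2.5 equiv), i-Pr2NEt, CH2Cl2, 0 °C → rt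
Reagents that add atoms: chloromethyl methyl ether, COCCl
Why: O-Alkylation of both phenols (Williamson-type acetal ether formation) under amine base should proceed cleanly and installs the two MOM groups that later direct the ortho-lithiation at the carbon between them.

Step 2
Reactants: 2 1-chloro-3,5-bis(methoxymethoxy)benzene; 3 prenyl bromide (1-bromo-3-methylbut-2-ene)
Product: 5 5-chloro-1,3-bis(methoxymethoxy)-2-(3-methylbut-2-en-1-yl)benzene, via aryllithium 4 (not isolated)
Conditions: n-BuLi, THF, −20 → 0 °C; CuBr·SMe2 (10 mol %), 3, −78 °C → rt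
Reagents that add atoms: none
Why: Directed ortho-metalation should remove the proton flanked by both MOM ethers, the kinetically most activated site, and copper-catalysed allylic substitution of the aryllithium at the primary carbon of 3 should then give the linear prenyl group between the two oxygens.

Step 3
Reactants: 5 5-chloro-1,3-bis(methoxymethoxy)-2-(3-methylbut-2-en-1-yl)benzene
Product: 7 2-bromo-1-chloro-3,5-bis(methoxymethoxy)-4-(3-methylbut-2-en-1-yl)benzene, via aryllithium 6 (not isolated)
Conditions: n-BuLi, TMEDA, THF, −78 °C; BrCl2C–CCl2Br, −78 °C → rt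
Reagents that add atoms: 1,2-dibromo-1,1,2,2-tetrachloroethane, BrC(Cl)(Cl)C(Cl)(Cl)Br
Why: A second directed ortho-metalation should take the ring proton flanked by a MOM ether and chlorine (the two open positions are equivalent by symmetry), and quenching the aryllithium at −78 °C with a positive-bromine donor brominates the ring without exposing the prenyl alkene to Br2 or letting the ortho-chloro aryllithium lose LiCl.

Step 4
Reactants: 7 2-bromo-1-chloro-3,5-bis(methoxymethoxy)-4-(3-methylbut-2-en-1-yl)benzene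
Product: 8 4-bromo-5-chloro-2-(3-methylbut-2-en-1-yl)benzene-1,3-diol
Conditions: HCl (cat.), MeOH, rt
Reagents that add atoms: none
Why: Acid-catalysed acetal methanolysis of the two aryl MOM ethers is fast at room temperature in dilute HCl, where cyclisation of the halogen-deactivated ortho-prenyl resorcinol to a chroman should remain slow.

Step 5
Reactants: 8 4-bromo-5-chloro-2-(3-methylbut-2-en-1-yl)benzene-1,3-diol
Product: 12 3-chloro-5-hydroxy-6-(3-methylbut-2-en-1-yl)-2-(trimethylsilyl)phenyl trifluoromethanesulfonate, via bis(trimethylsilyl) ether 9 (not isolated), via lithium phenoxide 10 (not isolated), via silyl ether triflate 11 (not isolated)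
Conditions: HMDS, THF, 65 °C, then evaporation; n-BuLi (1.05 equiv), THF, −78 °C; Tf2O, −78 → 0 °C; citric acid, MeOH, rt
Reagents that add atoms: hexamethyldisilazane, C[Si](C)(C)N[Si](C)(C)C; trifluoromethanesulfonic anhydride, O=S(=O)(OS(=O)(=O)C(F)(F)F)C(F)(F)F
Why: After O-silylation, bromine–lithium exchange triggers a retro-Brook (O→C 1,3-silyl) rearrangement that can only draw silicon from the oxygen next to the lithiated carbon, so the phenoxide trapped as triflate is necessarily the one beside the new C–Si bond, and mild methanolysis then frees the other, still O-silylated phenol.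

Step 6
Reactants: 12 3-chloro-5-hydroxy-6-(3-methylbut-2-en-1-yl)-2-(trimethylsilyl)phenyl trifluoromethanesulfonate
Product: 13 3-chloro-5-(methoxymethoxy)-6-(3-methylbut-2-en-1-yl)-2-(trimethylsilyl)phenyl trifluoromethanesulfonate
Conditions: MOMCl, i-Pr2NEt, CH2Cl2, 0 °C → rt
Reagents that add atoms: chloromethyl methyl ether, COCCl
Why: O-Alkylation of the one free phenol under amine base avoids fluoride and alkoxide, either of which would trigger the ortho-silylaryl triflate.

Step 7
Reactants: 14 3,5-dibromo-4-hydroxybenzaldehyde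
Product: 15 3,5-dibromo-4-(methoxymethoxy)benzaldehyde
Conditions: MOMCl, i-Pr2NEt, CH2Cl2, 0 °C → rt
Reagents that add atoms: chloromethyl methyl ether, COCCl
Why: O-Alkylation of the acidic 2,6-dibromophenol masks it as the same acetal used elsewhere, so that one acidic step at the end frees all hydroxyl groups.

Step 8
Reactants: 15 3,5-dibromo-4-(methoxymethoxy)benzaldehyde; 16 tributyl(3-methylbut-2-en-1-yl)stannane
Product: 17 4-(methoxymethoxy)-3,5-bis(3-methylbut-2-en-1-yl)benzaldehyde
Conditions: 16 (2.5 equiv), Pd(PPh3)4 (10 mol %), DMF, 100 °C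
Reagents that add atoms: none
Why: Twofold Stille coupling: oxidative addition of zerovalent palladium into the C–Br bonds activated by the para formyl group, allyl transfer from tin and reductive elimination at the less hindered allyl terminus should give two linear prenyl groups under neutral conditions that spare the aldehyde and the MOM ether.

Step 9
Reactants: 18 glycolic acid (2-hydroxyacetic acid)
Product: 20 2-(methoxymethoxy)acetic acid, via methoxymethyl ester 19 (not isolated)
Conditions: MOMCl (2.4 equiv), i-Pr2NEt, CH2Cl2, 0 °C → rt; LiOH, THF/H2O, 0 °C; HCl to pH 3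
Reagents that add atoms: chloromethyl methyl ether, COCCl; lithium hydroxide, [Li+].[OH-]
Why: Exhaustive O-alkylation followed by saponification, in which hydroxide attacks only the ester carbonyl of the acyloxymethyl acetal, should leave the base-stable MOM ether of the alcohol in place.

Step 10
Reactants: 20 2-(methoxymethoxy)acetic acid; 21 (4S)-4-benzyl-1,3-oxazolidin-2-one
Product: 23 (4S)-4-benzyl-3-[2-(methoxymethoxy)acetyl]-1,3-oxazolidin-2-one, via mixed pivalic anhydride 22 (not isolated)
Conditions: PivCl, Et3N, THF, −20 °C; 21, LiCl, rt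
Reagents that add atoms: none
Why: N-Acylation of the oxazolidinone by the mixed pivalic anhydride, LiCl and Et3N making the carbamate nitrogen nucleophilic enough, is a standard route to N-glycolyl imides, attack occurring at the less hindered alkoxyacetyl carbonyl.

Step 11
Reactants: 23 (4S)-4-benzyl-3-[2-(methoxymethoxy)acetyl]-1,3-oxazolidin-2-one; 17 4-(methoxymethoxy)-3,5-bis(3-methylbut-2-en-1-yl)benzaldehyde
Product: 25 (4S)-4-benzyl-3-[(2R,3R)-3-hydroxy-2-(methoxymethoxy)-3-[4-(methoxymethoxy)-3,5-bis(3-methylbut-2-en-1-yl)phenyl]propanoyl]-1,3-oxazolidin-2-one, via trimethylsilyl ether 24 (not isolated)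
Conditions: MgCl2 (20 mol %), Et3N, TMSCl, EtOAc, rt; PPTS (cat.), MeOH, 0 °C
Reagents that add atoms: none
Why: Magnesium halide-catalysed anti-selective Evans aldol reaction: the chelated (Z)-magnesium enolate of 23 should add to the non-enolisable aldehyde through a boat transition state on the face opposite the benzyl group, which sets the α-carbon (later C3) as R and the carbinol carbon (later C2) as R in an anti relationship, while silylation of the aldolate by TMSCl makes the reversible addition productive.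

Step 12
Reactants: 25 (4S)-4-benzyl-3-[(2R,3R)-3-hydroxy-2-(methoxymethoxy)-3-[4-(methoxymethoxy)-3,5-bis(3-methylbut-2-en-1-yl)phenyl]propanoyl]-1,3-oxazolidin-2-one
Product: 26 methyl (2R,3R)-3-hydroxy-2-(methoxymethoxy)-3-[4-(methoxymethoxy)-3,5-bis(3-methylbut-2-en-1-yl)phenyl]propanoate
Conditions: MeMgBr (1.5 equiv), MeOH, CH2Cl2, 0 °C; aq. NH4Cl
Reagents that add atoms: methanol, CO
Why: Transesterification by bromomagnesium methoxide at the activated exocyclic imide carbonyl releases the auxiliary, and the chelated magnesium aldolate resists retro-aldol cleavage and α-epimerisation, so the anti (2R,3R) pair should be kept.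

Step 13
Reactants: 26 methyl (2R,3R)-3-hydroxy-2-(methoxymethoxy)-3-[4-(methoxymethoxy)-3,5-bis(3-methylbut-2-en-1-yl)phenyl]propanoate; 13 3-chloro-5-(methoxymethoxy)-6-(3-methylbut-2-en-1-yl)-2-(trimethylsilyl)phenyl trifluoromethanesulfonate
Product: 28 (2R,3R)-5-chloro-3,7-bis(methoxymethoxy)-2-[4-(methoxymethoxy)-3,5-bis(3-methylbut-2-en-1-yl)phenyl]-8-(3-methylbut-2-en-1-yl)-2,3-dihydro-4H-chromen-4-one, via aryne 27 (not isolated)
Conditions: CsF (4 equiv), 4 Å molecular sieves, THF, 50 °C; 13 (1.3 equiv) added over 6 h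
Reagents that add atoms: none
Why: Proposed new method: fluoride attacks the silicon of 13 and triflate leaves, giving aryne 27 (C4a≡C8a), to which the fluoride-bound hydroxyl of 26 adds as an alkoxide at C8a (O1–C8a), and the resulting C4a aryl anion, now held within reach of the ester carbon, attacks it and expels methoxide (C4–C4a). The closest known reaction types are the aryne annulation of salicylate esters to xanthones and the insertion of arynes into carboxylic acid C–O bonds, both of which pair O-arylation with acyl capture by the aryl anion; what is new is an aliphatic, aldol-derived alkoxide as the oxygen partner. Ring C closes by a 6-exo-trig acyl substitution. No stereocenter is formed and none is touched: the C–O bonds at C2 and C3 stay intact, so the anti (2R,3R) pair of 26 becomes the trans (2R,3R) pair of 28, and any epimerisation at C3 next to the new ketone would lead back to the favoured diequatorial trans isomer. The step needs regioselective O-attack at C8a, which the C5 chlorine should secure by distorting the aryne so that negative charge builds on the neighbouring C4a, even though the C8 prenyl group hinders C8a. It also needs acyl capture to outrun protonation of the aryl anion and retro-aldol of the alkoxide, which the non-acidic solvent THF, excess CsF as HF acceptor and slow release of the aryne at low alkoxide concentration are chosen to favour.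

Step 14
Reactants: 28 (2R,3R)-5-chloro-3,7-bis(methoxymethoxy)-2-[4-(methoxymethoxy)-3,5-bis(3-methylbut-2-en-1-yl)phenyl]-8-(3-methylbut-2-en-1-yl)-2,3-dihydro-4H-chromen-4-one
Product: 29 (2R,3R)-3,7-bis(methoxymethoxy)-2-[4-(methoxymethoxy)-3,5-bis(3-methylbut-2-en-1-yl)phenyl]-8-(3-methylbut-2-en-1-yl)-2,3-dihydro-4H-chromen-4-one
Conditions: Pd(OAc)2 (5 mol %), 2-dicyclohexylphosphino-2′,4′,6′-triisopropylbiphenyl (10 mol %), HCO2Na (3 equiv), DMF, 70 °C
Reagents that add atoms: none
Why: Palladium-catalysed transfer hydrodechlorination: zerovalent palladium with the bulky electron-rich biaryl phosphine inserts into the C5–Cl bond activated by the neighbouring ketone, formate exchanges for chloride and loses CO2 to give an aryl palladium hydride that reductively eliminates, under weakly basic conditions that should leave the prenyl alkenes, the acetals and both stereocenters alone.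

Step 15
Reactants: 29 (2R,3R)-3,7-bis(methoxymethoxy)-2-[4-(methoxymethoxy)-3,5-bis(3-methylbut-2-en-1-yl)phenyl]-8-(3-methylbut-2-en-1-yl)-2,3-dihydro-4H-chromen-4-one
Product: 30 (2R,3R)-3,7-dihydroxy-2-[4-hydroxy-3,5-bis(3-methylbut-2-en-1-yl)phenyl]-8-(3-methylbut-2-en-1-yl)-2,3-dihydro-4H-chromen-4-one
Conditions: HCl (3 M) in MeOH, 40 °C
Reagents that add atoms: none
Why: Acid-catalysed transacetalisation of the three MOM groups to dimethoxymethane frees the two phenols and the C3 hydroxyl without breaking a bond at C2 or C3, the moderate temperature being chosen to keep acid-promoted chroman formation from the ortho-prenyl phenols slow.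

**Compound list**

1 | 5-chlororesorcinol (5-chlorobenzene-1,3-diol) | Oc1cc(O)cc(Cl)c1 | starting material
2 | 1-chloro-3,5-bis(methoxymethoxy)benzene | COCOc1cc(Cl)cc(OCOC)c1 | intermediate
3 | prenyl bromide (1-bromo-3-methylbut-2-ene) | CC(C)=CCBr | starting material
4 | [4-chloro-2,6-bis(methoxymethoxy)phenyl]lithium (not isolated) | [Li]c1c(OCOC)cc(Cl)cc1OCOC | intermediate
5 | 5-chloro-1,3-bis(methoxymethoxy)-2-(3-methylbut-2-en-1-yl)benzene | COCOc1cc(Cl)cc(OCOC)c1CC=C(C)C | intermediate
6 | [6-chloro-2,4-bis(methoxymethoxy)-3-(3-methylbut-2-en-1-yl)phenyl]lithium (not isolated) | [Li]c1c(Cl)cc(OCOC)c(CC=C(C)C)c1OCOC | intermediate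
7 | 2-bromo-1-chloro-3,5-bis(methoxymethoxy)-4-(3-methylbut-2-en-1-yl)benzene | Brc1c(Cl)cc(OCOC)c(CC=C(C)C)c1OCOC | intermediate
8 | 4-bromo-5-chloro-2-(3-methylbut-2-en-1-yl)benzene-1,3-diol | Oc1cc(Cl)c(Br)c(O)c1CC=C(C)C | intermediate
9 | 2-bromo-1-chloro-4-(3-methylbut-2-en-1-yl)-3,5-bis[(trimethylsilyl)oxy]benzene (not isolated) | C[Si](C)(C)Oc1cc(Cl)c(Br)c(O[Si](C)(C)C)c1CC=C(C)C | intermediate
10 | lithium 3-chloro-6-(3-methylbut-2-en-1-yl)-2-(trimethylsilyl)-5-[(trimethylsilyl)oxy]phenolate (not isolated) | [Li+].[O-]c1c(CC=C(C)C)c(O[Si](C)(C)C)cc(Cl)c1[Si](C)(C)C | intermediate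
11 | 3-chloro-6-(3-methylbut-2-en-1-yl)-2-(trimethylsilyl)-5-[(trimethylsilyl)oxy]phenyl trifluoromethanesulfonate (not isolated) | C[Si](C)(C)Oc1cc(Cl)c([Si](C)(C)C)c(OS(=O)(=O)C(F)(F)F)c1CC=C(C)C | intermediate
12 | 3-chloro-5-hydroxy-6-(3-methylbut-2-en-1-yl)-2-(trimethylsilyl)phenyl trifluoromethanesulfonate | C[Si](C)(C)c1c(Cl)cc(O)c(CC=C(C)C)c1OS(=O)(=O)C(F)(F)F | intermediate
13 | 3-chloro-5-(methoxymethoxy)-6-(3-methylbut-2-en-1-yl)-2-(trimethylsilyl)phenyl trifluoromethanesulfonate | C[Si](C)(C)c1c(Cl)cc(OCOC)c(CC=C(C)C)c1OS(=O)(=O)C(F)(F)F | intermediate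
14 | 3,5-dibromo-4-hydroxybenzaldehyde | O=Cc1cc(Br)c(O)c(Br)c1 | starting material
15 | 3,5-dibromo-4-(methoxymethoxy)benzaldehyde | COCOc1c(Br)cc(C=O)cc1Br | intermediate
16 | tributyl(3-methylbut-2-en-1-yl)stannane | CCCC[Sn](CCCC)(CCCC)CC=C(C)C | starting material
17 | 4-(methoxymethoxy)-3,5-bis(3-methylbut-2-en-1-yl)benzaldehyde | COCOc1c(CC=C(C)C)cc(C=O)cc1CC=C(C)C | intermediate
18 | glycolic acid (2-hydroxyacetic acid) | OCC(=O)O | starting material
19 | methoxymethyl 2-(methoxymethoxy)acetate (not isolated) | COCOCC(=O)OCOC | intermediate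
20 | 2-(methoxymethoxy)acetic acid | COCOCC(=O)O | intermediate
21 | (4S)-4-benzyl-1,3-oxazolidin-2-one | O=C1N[C@@H](Cc2ccccc2)CO1 | starting material
22 | 2-(methoxymethoxy)acetic 2,2-dimethylpropanoic anhydride (not isolated) | COCOCC(=O)OC(=O)C(C)(C)C | intermediate
23 | (4S)-4-benzyl-3-[2-(methoxymethoxy)acetyl]-1,3-oxazolidin-2-one | COCOCC(=O)N1[C@@H](Cc2ccccc2)COC1=O | intermediate
24 | (4S)-4-benzyl-3-[(2R,3R)-2-(methoxymethoxy)-3-[4-(methoxymethoxy)-3,5-bis(3-methylbut-2-en-1-yl)phenyl]-3-[(trimethylsilyl)oxy]propanoyl]-1,3-oxazolidin-2-one (not isolated) | COCOc1c(CC=C(C)C)cc(cc1CC=C(C)C)[C@@H](O[Si](C)(C)C)[C@@H](OCOC)C(=O)N1[C@@H](Cc2ccccc2)COC1=O | intermediate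
25 | (4S)-4-benzyl-3-[(2R,3R)-3-hydroxy-2-(methoxymethoxy)-3-[4-(methoxymethoxy)-3,5-bis(3-methylbut-2-en-1-yl)phenyl]propanoyl]-1,3-oxazolidin-2-one | COCOc1c(CC=C(C)C)cc(cc1CC=C(C)C)[C@@H](O)[C@@H](OCOC)C(=O)N1[C@@H](Cc2ccccc2)COC1=O | intermediate
26 | methyl (2R,3R)-3-hydroxy-2-(methoxymethoxy)-3-[4-(methoxymethoxy)-3,5-bis(3-methylbut-2-en-1-yl)phenyl]propanoate | COCOc1c(CC=C(C)C)cc(cc1CC=C(C)C)[C@@H](O)[C@@H](OCOC)C(=O)OC | intermediate
27 | 3-chloro-5-(methoxymethoxy)-6-(3-methylbut-2-en-1-yl)benzyne (1,2-didehydrobenzene; not isolated) | COCOC1=C(CC=C(C)C)C#CC(Cl)=C1 | intermediate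
28 | (2R,3R)-5-chloro-3,7-bis(methoxymethoxy)-2-[4-(methoxymethoxy)-3,5-bis(3-methylbut-2-en-1-yl)phenyl]-8-(3-methylbut-2-en-1-yl)-2,3-dihydro-4H-chromen-4-one | COCOc1c(CC=C(C)C)cc(cc1CC=C(C)C)[C@H]1Oc2c(c(Cl)cc(OCOC)c2CC=C(C)C)C(=O)[C@@H]1OCOC | intermediate
29 | (2R,3R)-3,7-bis(methoxymethoxy)-2-[4-(methoxymethoxy)-3,5-bis(3-methylbut-2-en-1-yl)phenyl]-8-(3-methylbut-2-en-1-yl)-2,3-dihydro-4H-chromen-4-one | COCOc1c(CC=C(C)C)cc(cc1CC=C(C)C)[C@H]1Oc2c(ccc(OCOC)c2CC=C(C)C)C(=O)[C@@H]1OCOC | intermediate
30 | (2R,3R)-3,7-dihydroxy-2-[4-hydroxy-3,5-bis(3-methylbut-2-en-1-yl)phenyl]-8-(3-methylbut-2-en-1-yl)-2,3-dihydro-4H-chromen-4-one | CC(C)=CCc1cc([C@H]2Oc3c(ccc(O)c3CC=C(C)C)C(=O)[C@@H]2O)cc(CC=C(C)C)c1O | target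

**Step count**

Total steps: 15. Longest linear sequence: 9 steps (1–6, then 13–15).

**Steps most likely to fail**

Step 13. The C4a anion may be protonated before it reaches the ester, which would leave an open aryl ether. The alkoxide may also fragment by retro-aldol, the oxygen may add at C4a instead of C8a, or the aryne may be consumed in ene reactions with prenyl groups. The fallback uses only known reactions: it builds the flavanonol by the classical chalcone epoxide route, setting out from aldehyde 17 and returning to the route at the target 30. Commercial 1-(2,4-dihydroxyphenyl)ethan-1-one is C-prenylated at C3 with 3 (aq. KOH) to 1-[2,4-dihydroxy-3-(3-methylbut-2-en-1-yl)phenyl]ethan-1-one F1. This is protected (MOMCl, NaH, DMF) as 1-[2,4-bis(methoxymethoxy)-3-(3-methylbut-2-en-1-yl)phenyl]ethan-1-one F2. Claisen–Schmidt condensation of F2 with 17 (KOH, EtOH) should give (E)-1-[2,4-bis(methoxymethoxy)-3-(3-methylbut-2-en-1-yl)phenyl]-3-[4-(methoxymethoxy)-3,5-bis(3-methylbut-2-en-1-yl)phenyl]prop-2-en-1-one F3. Juliá–Colonna epoxidation (poly-L-leucine, urea–H2O2, DBU, THF) is a nucleophilic epoxidation that leaves the prenyl alkenes alone, and is expected to deliver [2,4-bis(methoxymethoxy)-3-(3-methylbut-2-en-1-yl)phenyl]{(2R,3S)-3-[4-(methoxymethoxy)-3,5-bis(3-methylbut-2-en-1-yl)phenyl]oxiran-2-yl}methanone F4. HCl in MeOH then removes the MOM groups, and the freed 2′-phenol opens the epoxide at the benzylic carbon with inversion, which should give the trans (2R,3R) dihydroflavonol 30 directly.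

Step 11. The α-alkoxy group may perturb the magnesium chelate and the electron-rich aldehyde is a weak electrophile, so facial or anti selectivity may be poor or the addition may stall. The fallback sets only the benzylic center by aldol and lets C3 settle thermodynamically; it sets out from 23 and 17 and returns at 28. A boron-mediated Evans syn aldol (Bu2BOTf, Et3N, CH2Cl2, −78 → 0 °C) should give (4S)-4-benzyl-3-[(2S,3R)-3-hydroxy-2-(methoxymethoxy)-3-[4-(methoxymethoxy)-3,5-bis(3-methylbut-2-en-1-yl)phenyl]propanoyl]-1,3-oxazolidin-2-one F5. Methanolysis as in step 12 gives methyl (2S,3R)-3-hydroxy-2-(methoxymethoxy)-3-[4-(methoxymethoxy)-3,5-bis(3-methylbut-2-en-1-yl)phenyl]propanoate F6. Annulation with 13 as in step 13 gives the cis compound (2R,3S)-5-chloro-3,7-bis(methoxymethoxy)-2-[4-(methoxymethoxy)-3,5-bis(3-methylbut-2-en-1-yl)phenyl]-8-(3-methylbut-2-en-1-yl)-2,3-dihydro-4H-chromen-4-one F7. Base-mediated epimerisation at C3, α to the ketone (DBU, toluene, rt), should then move F7 to the favoured trans isomer 28.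

Step 15. The C3 alkyl acetal cleaves more slowly than the aryl acetals, and during that time the freed ortho-prenyl phenols may cyclise onto their alkenes under acid. The fallback splits the deprotection into two stages of different mechanism, setting out from 29 and returning at 30. Catalytic HCl in MeOH at rt should remove only the two aryl MOM groups and give (2R,3R)-7-hydroxy-2-[4-hydroxy-3,5-bis(3-methylbut-2-en-1-yl)phenyl]-3-(methoxymethoxy)-8-(3-methylbut-2-en-1-yl)-2,3-dihydro-4H-chromen-4-one F8. The remaining acetal is then cleaved without protic acid by ZnBr2 and n-PrSH in CH2Cl2 at 0 °C (Lewis acid activation and thiol capture of the methoxymethyl group), giving 30.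

**Further compounds**

F1 | step 13 | 1-[2,4-dihydroxy-3-(3-methylbut-2-en-1-yl)phenyl]ethan-1-one | CC(=O)c1ccc(O)c(CC=C(C)C)c1O
F2 | step 13 | 1-[2,4-bis(methoxymethoxy)-3-(3-methylbut-2-en-1-yl)phenyl]ethan-1-one | CC(=O)c1ccc(OCOC)c(CC=C(C)C)c1OCOC
F3 | step 13 | (E)-1-[2,4-bis(methoxymethoxy)-3-(3-methylbut-2-en-1-yl)phenyl]-3-[4-(methoxymethoxy)-3,5-bis(3-methylbut-2-en-1-yl)phenyl]prop-2-en-1-one | COCOc1ccc(C(=O)/C=C/c2cc(CC=C(C)C)c(OCOC)c(CC=C(C)C)c2)c(OCOC)c1CC=C(C)C
F4 | step 13 | [2,4-bis(methoxymethoxy)-3-(3-methylbut-2-en-1-yl)phenyl]{(2R,3S)-3-[4-(methoxymethoxy)-3,5-bis(3-methylbut-2-en-1-yl)phenyl]oxiran-2-yl}methanone | COCOc1ccc(C(=O)[C@@H]2O[C@H]2c3cc(CC=C(C)C)c(OCOC)c(CC=C(C)C)c3)c(OCOC)c1CC=C(C)C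
F5 | step 11 | (4S)-4-benzyl-3-[(2S,3R)-3-hydroxy-2-(methoxymethoxy)-3-[4-(methoxymethoxy)-3,5-bis(3-methylbut-2-en-1-yl)phenyl]propanoyl]-1,3-oxazolidin-2-one | COCOc1c(CC=C(C)C)cc(cc1CC=C(C)C)[C@@H](O)[C@H](OCOC)C(=O)N1[C@@H](Cc2ccccc2)COC1=O
F6 | step 11 | methyl (2S,3R)-3-hydroxy-2-(methoxymethoxy)-3-[4-(methoxymethoxy)-3,5-bis(3-methylbut-2-en-1-yl)phenyl]propanoate | COCOc1c(CC=C(C)C)cc(cc1CC=C(C)C)[C@@H](O)[C@H](OCOC)C(=O)OC
F7 | step 11 | (2R,3S)-5-chloro-3,7-bis(methoxymethoxy)-2-[4-(methoxymethoxy)-3,5-bis(3-methylbut-2-en-1-yl)phenyl]-8-(3-methylbut-2-en-1-yl)-2,3-dihydro-4H-chromen-4-one | COCOc1c(CC=C(C)C)cc(cc1CC=C(C)C)[C@H]1Oc2c(c(Cl)cc(OCOC)c2CC=C(C)C)C(=O)[C@H]1OCOC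
F8 | step 15 | (2R,3R)-7-hydroxy-2-[4-hydroxy-3,5-bis(3-methylbut-2-en-1-yl)phenyl]-3-(methoxymethoxy)-8-(3-methylbut-2-en-1-yl)-2,3-dihydro-4H-chromen-4-one | CC(C)=CCc1cc([C@H]2Oc3c(ccc(O)c3CC=C(C)C)C(=O)[C@@H]2OCOC)cc(CC=C(C)C)c1O
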